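Ring C is taken apart at three bonds: O1–C8a, C4–C4a and O1–C2. The feature exploited is that C8a and C4a are neighbouring carbons of ring A. They carry O1 and C4 and are bordered by the oxygenated C8 and C5, so ring A maps onto 3,4,5,6-tetramethoxybenzyne, whose two reactive carbons are related by a mirror plane. In one operation this aryne takes the carboxyl group of a ring B arylpropiolic acid between its termini, and the liberated phenoxide closes the pyranone. The precursors are a fully substituted ortho-silylaryl triflate and 2-benzyloxy-4,5-dimethoxyphenylpropiolic acid. One BCl3 treatment then unmasks 5-OH and 2'-OH.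

Key step: step 9

Assumption: in step 5 the crude silyl ether is only stripped of volatiles and carried on without purification, so silylation, silyl shift and triflation are counted as one step.

Step 1
Reactants: 1 2,3,4-trimethoxybenzaldehyde
Product: 2 5-bromo-2,3,4-trimethoxybenzaldehyde
Conditions: NBS, DMF, rt, dark
Reagents that add atoms: N-bromosuccinimide, O=C1CCC(=O)N1Br
Why: Electrophilic aromatic bromination goes to C5, which is para to the 2-OMe, ortho to the 4-OMe and meta to the formyl group, whereas C6 is served only by the twisted, weakly donating 3-OMe.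

Step 2
Reactants: 2 5-bromo-2,3,4-trimethoxybenzaldehyde
Product: 3 2,3,4,5-tetramethoxybenzaldehyde
Conditions: NaOMe (MeOH), CuBr (cat.), DMF, 110 °C, N2
Reagents that add atoms: sodium methoxide, [Na+].[O-]C
Why: Ullmann-type copper-catalysed methoxylation of an aryl bromide should work because the non-enolisable aldehyde is reversibly masked as its hemiacetal alkoxide in methanolic methoxide, and excluding water suppresses a Cannizzaro reaction.

Step 3
Reactants: 3 2,3,4,5-tetramethoxybenzaldehyde
Product: 4 2-bromo-3,4,5,6-tetramethoxybenzaldehyde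
Conditions: NBS, DMF, rt, dark
Reagents that add atoms: N-bromosuccinimide, O=C1CCC(=O)N1Br
Why: Electrophilic aromatic bromination can only take the single remaining ring C–H, and running it on the formyl-deactivated ring rather than on the later hydroquinone-type phenol avoids oxidation to a quinone.

Step 4
Reactants: 4 2-bromo-3,4,5,6-tetramethoxybenzaldehyde
Product: 6 2-bromo-3,4,5,6-tetramethoxyphenol, via aryl formate 5 (not isolated)
Conditions: mCPBA, CH2Cl2, 0 °C → rt; then K2CO3 (cat.), MeOH, rt
Reagents that add atoms: meta-chloroperoxybenzoic acid, O=C(OO)c1cccc(Cl)c1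
Why: In this Baeyer–Villiger oxidation the very electron-rich aryl group migrates in preference to hydride, and the labile aryl formate is then cleaved by base-catalysed methanolysis.

Step 5
Reactants: 6 2-bromo-3,4,5,6-tetramethoxyphenol
Product: 9 2,3,4,5-tetramethoxy-6-(trimethylsilyl)phenyl trifluoromethanesulfonate, via aryl silyl ether 7 (not isolated), via lithium silylphenoxide 8 (not isolated)
Conditions: HMDS, THF, reflux, then evaporation; n-BuLi, THF, −78 °C; Tf2O, −78 °C → rt
Reagents that add atoms: hexamethyldisilazane, C[Si](C)(C)N[Si](C)(C)C; trifluoromethanesulfonic anhydride, O=S(=O)(OS(=O)(=O)C(F)(F)F)C(F)(F)F; n-butyllithium, [Li]CCCC (supplies only the lithium of 8)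
Why: HMDS silylates the phenol, bromine–lithium exchange triggers a retro-Brook 1,3-shift of silicon from oxygen to carbon driven by formation of the lithium phenoxide, and Tf2O traps that phenoxide, which is the standard conversion of ortho-bromophenols into ortho-silylaryl triflates and cannot be disturbed by ortho-lithiation because the ring carries no hydrogen.

Step 6
Reactants: 10 2-hydroxy-4,5-dimethoxybenzaldehyde
Product: 11 2-(benzyloxy)-4,5-dimethoxybenzaldehyde
Conditions: BnBr, K2CO3, DMF, 60 °C
Reagents that add atoms: benzyl bromide, BrCc1ccccc1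
Why: Williamson ether synthesis on the phenoxide installs a group that tolerates n-BuLi and hot CsF, blocks the 2'-oxygen from attacking the alkyne later, and leaves with BCl3.

Step 7
Reactants: 11 2-(benzyloxy)-4,5-dimethoxybenzaldehyde
Product: 12 1-(benzyloxy)-2-(2,2-dibromovinyl)-4,5-dimethoxybenzene
Conditions: CBr4, PPh3, CH2Cl2, 0 °C
Reagents that add atoms: carbon tetrabromide, BrC(Br)(Br)Br
Why: Corey–Fuchs dibromoolefination is a Wittig-type reaction of the aldehyde with the dibromomethylene ylide generated from CBr4 and PPh3, and it tolerates aryl ethers.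

Step 8
Reactants: 12 1-(benzyloxy)-2-(2,2-dibromovinyl)-4,5-dimethoxybenzene
Product: 14 3-[2-(benzyloxy)-4,5-dimethoxyphenyl]propiolic acid, via lithium acetylide 13 (not isolated)
Conditions: n-BuLi (2.2 equiv), THF, −78 → −20 °C; CO2, −78 °C → rt; 1 M HCl
Reagents that add atoms: carbon dioxide, O=C=O; n-butyllithium, [Li]CCCC (supplies only the lithium of 13)
Why: In the second stage of the Corey–Fuchs reaction n-BuLi removes HBr and exchanges the remaining bromine to give the lithium acetylide, which CO2 carboxylates, while the benzyl ether is inert at low temperature.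

Step 9
Reactants: 9 2,3,4,5-tetramethoxy-6-(trimethylsilyl)phenyl trifluoromethanesulfonate (1.5 equiv); 14 3-[2-(benzyloxy)-4,5-dimethoxyphenyl]propiolic acid
Product: 17 2-[2-(benzyloxy)-4,5-dimethoxyphenyl]-5,6,7,8-tetramethoxy-4H-chromen-4-one, via tetramethoxybenzyne 15 (not isolated), via hydroxyaryl ynone 16 (not isolated)
Conditions: CsF (4 equiv), THF (0.02 M), sealed tube, 125 °C
Reagents that add atoms: none
Why: Fluoride strips the silyl group of 9 and triflate departs to give aryne 15; the carboxylate of 14 adds through oxygen to one aryne carbon (O1–C8a), the adjacent aryl anion attacks the ester carbonyl (C4–C4a), and the four-membered benzoxetene alkoxide collapses by C–O cleavage to the phenoxide of ynone 16. The closest known reaction type is the formal insertion of arynes into the C–O bond of carboxylic acids, which with arylpropiolic acids is known to run on to flavones. Ring C closes by 6-endo-dig oxa-Michael addition of that phenoxide to the aryl-bearing alkyne carbon (O1–C2), and the acid proton ends up on C3. No stereocentre is formed, and the insertion poses no regiochemical question because a mirror plane makes the two aryne carbons of 15 identical. Acyl transfer must outrun protonation of the aryl anion, which would stop at simple O-arylation; high dilution, heat and excess sparingly soluble CsF, which holds the acid proton as bifluoride and releases the aryne slowly, favour the intramolecular path. The 6-endo closure must beat the 5-exo one, which the conjugate polarisation of the ynone and the aprotic medium secure, since the 5-exo vinyl anion is not trapped and reverts, while the benzyl ether keeps the 2'-oxygen from competing.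

Step 10
Reactants: 17 2-[2-(benzyloxy)-4,5-dimethoxyphenyl]-5,6,7,8-tetramethoxy-4H-chromen-4-one
Product: 18 5-hydroxy-2-(2-hydroxy-4,5-dimethoxyphenyl)-6,7,8-trimethoxy-4H-chromen-4-one (agehoustin F)
Conditions: BCl3 (1 M in CH2Cl2), C6HMe5, CH2Cl2, −78 → 0 °C; then aq. HCl, MeOH
Reagents that add atoms: none
Why: In this chelation-controlled Lewis acid ether cleavage BCl3 bridges the C4 carbonyl and the peri 5-OMe in a six-membered chelate so that chloride removes only that methyl group, while the same reagent ionises the benzyl ether and pentamethylbenzene intercepts the benzyl cation by Friedel–Crafts capture before it can attack the nucleophilic C3' of ring B.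

Compound list
1 | 2,3,4-trimethoxybenzaldehyde | COc1ccc(C=O)c(OC)c1OC | starting material
2 | 5-bromo-2,3,4-trimethoxybenzaldehyde | COc1c(Br)cc(C=O)c(OC)c1OC | intermediate
3 | 2,3,4,5-tetramethoxybenzaldehyde | COc1cc(C=O)c(OC)c(OC)c1OC | intermediate
4 | 2-bromo-3,4,5,6-tetramethoxybenzaldehyde | COc1c(Br)c(C=O)c(OC)c(OC)c1OC | intermediate
5 | 2-bromo-3,4,5,6-tetramethoxyphenyl formate | COc1c(Br)c(OC=O)c(OC)c(OC)c1OC | intermediate
6 | 2-bromo-3,4,5,6-tetramethoxyphenol | COc1c(Br)c(O)c(OC)c(OC)c1OC | intermediate
7 | (2-bromo-3,4,5,6-tetramethoxyphenoxy)trimethylsilane | COc1c(Br)c(O[Si](C)(C)C)c(OC)c(OC)c1OC | intermediate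
8 | lithium 2,3,4,5-tetramethoxy-6-(trimethylsilyl)phenoxide | [Li+].[O-]c1c(OC)c(OC)c(OC)c(OC)c1[Si](C)(C)C | intermediate
9 | 2,3,4,5-tetramethoxy-6-(trimethylsilyl)phenyl trifluoromethanesulfonate | COc1c(OC)c(OC)c(OS(=O)(=O)C(F)(F)F)c([Si](C)(C)C)c1OC | intermediate
10 | 2-hydroxy-4,5-dimethoxybenzaldehyde | COc1cc(O)c(C=O)cc1OC | starting material
11 | 2-(benzyloxy)-4,5-dimethoxybenzaldehyde | COc1cc(OCc2ccccc2)c(C=O)cc1OC | intermediate
12 | 1-(benzyloxy)-2-(2,2-dibromovinyl)-4,5-dimethoxybenzene | COc1cc(OCc2ccccc2)c(C=C(Br)Br)cc1OC | intermediate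
13 | {[2-(benzyloxy)-4,5-dimethoxyphenyl]ethynyl}lithium | [Li]C#Cc1cc(OC)c(OC)cc1OCc1ccccc1 | intermediate
14 | 3-[2-(benzyloxy)-4,5-dimethoxyphenyl]propiolic acid | COc1cc(OCc2ccccc2)c(C#CC(=O)O)cc1OC | intermediate
15 | 3,4,5,6-tetramethoxybenzyne | COC1=C(OC)C(OC)=C(OC)C#C1 | intermediate
16 | 3-[2-(benzyloxy)-4,5-dimethoxyphenyl]-1-(2-hydroxy-3,4,5,6-tetramethoxyphenyl)prop-2-yn-1-one (present as its phenoxide, drawn as the free phenol) | COc1cc(OCc2ccccc2)c(C#CC(=O)c2c(O)c(OC)c(OC)c(OC)c2OC)cc1OC | intermediate
17 | 2-[2-(benzyloxy)-4,5-dimethoxyphenyl]-5,6,7,8-tetramethoxy-4H-chromen-4-one | COc1cc(OCc2ccccc2)c(-c2cc(=O)c3c(OC)c(OC)c(OC)c(OC)c3o2)cc1OC | intermediate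
18 | 5-hydroxy-2-(2-hydroxy-4,5-dimethoxyphenyl)-6,7,8-trimethoxy-4H-chromen-4-one (agehoustin F) | COc1cc(O)c(-c2cc(=O)c3c(O)c(OC)c(OC)c(OC)c3o2)cc1OC | target

Total step count: 10. Longest linear sequence: 7 (steps 1–5, 9, 10). The propiolic acid branch (steps 6–8) joins at step 9.

Steps most likely to fail

**Step 9.**
- The aryl anion may be protonated before the acyl shift, so that the reaction stops at O-arylation.
- The propiolic acid may lose CO2 thermally, the aryne may be captured by THF, or ring closure onto the donor-substituted alkyne may stall.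
- The fallback replaces the aryne logic by a chalcone route. It sets out from 3 and 11 and comes back at 17.
- Aldehyde 3 is taken through the Baeyer–Villiger and methanolysis protocol of step 4, by way of 2,3,4,5-tetramethoxyphenyl formate F1, to 2,3,4,5-tetramethoxyphenol F2.
- Friedel–Crafts C-acetylation at its only free ring position (AcOH, BF3·OEt2, 80 °C) should give 1-(2-hydroxy-3,4,5,6-tetramethoxyphenyl)ethan-1-one F3.
- Claisen–Schmidt condensation with 11 (KOH, EtOH, rt) should give (E)-3-[2-(benzyloxy)-4,5-dimethoxyphenyl]-1-(2-hydroxy-3,4,5,6-tetramethoxyphenyl)prop-2-en-1-one F4.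
- Oxidative cyclisation (I2 cat., DMSO, 130 °C) then leads to 17.

**Step 10.**
- Demethylation may continue on ring A once the 5-oxygen is bound to boron, the neighbouring 6-OMe being most exposed.
- Ring benzylation may occur if cation scavenging is too slow.
- The fallback separates the two deprotections into orthogonal operations. It sets out from 17 and comes back at 18.
- Hydrogenolysis (H2, Pd/C, EtOAc, rt) should give 2-(2-hydroxy-4,5-dimethoxyphenyl)-5,6,7,8-tetramethoxy-4H-chromen-4-one F5.
- The 5-OMe of F5 is then cleaved alone by the milder chelating system AlCl3 in MeCN, with an aqueous HCl work-up.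

**Step 2.**
- Hydride transfer between aldehyde molecules, reductive loss of bromine, or slow attack of methoxide on the activated methyl ethers may erode the methoxylation in hot base.
- The fallback brings in the fourth oxygen by oxidation instead of C–Br substitution. It sets out from 1 and comes back at 3.
- Baeyer–Villiger oxidation of 1 (mCPBA, CH2Cl2) gives 2,3,4-trimethoxyphenyl formate F6.
- Methanolysis (K2CO3 cat., MeOH) gives 2,3,4-trimethoxyphenol F7.
- O-Methylation (MeI, K2CO3, acetone) gives 1,2,3,4-tetramethoxybenzene F8.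
- Directed ortho-lithiation at either of its two equivalent C–H positions (n-BuLi, TMEDA, THF, 0 °C) gives (2,3,4,5-tetramethoxyphenyl)lithium F9, which is formylated with DMF to 3.

Further compounds
F1 | step 9 | 2,3,4,5-tetramethoxyphenyl formate | COc1cc(OC=O)c(OC)c(OC)c1OC
F2 | step 9 | 2,3,4,5-tetramethoxyphenol | COc1cc(O)c(OC)c(OC)c1OC
F3 | step 9 | 1-(2-hydroxy-3,4,5,6-tetramethoxyphenyl)ethan-1-one | CC(=O)c1c(O)c(OC)c(OC)c(OC)c1OC
F4 | step 9 | (E)-3-[2-(benzyloxy)-4,5-dimethoxyphenyl]-1-(2-hydroxy-3,4,5,6-tetramethoxyphenyl)prop-2-en-1-one | COc1cc(OCc2ccccc2)c(/C=C/C(=O)c2c(O)c(OC)c(OC)c(OC)c2OC)cc1OC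
F5 | step 10 | 2-(2-hydroxy-4,5-dimethoxyphenyl)-5,6,7,8-tetramethoxy-4H-chromen-4-one | COc1cc(O)c(-c2cc(=O)c3c(OC)c(OC)c(OC)c(OC)c3o2)cc1OC
F6 | step 2 | 2,3,4-trimethoxyphenyl formate | COc1ccc(OC=O)c(OC)c1OC
F7 | step 2 | 2,3,4-trimethoxyphenol | COc1ccc(O)c(OC)c1OC
F8 | step 2 | 1,2,3,4-tetramethoxybenzene | COc1ccc(OC)c(OC)c1OC
F9 | step 2 | (2,3,4,5-tetramethoxyphenyl)lithium | [Li]c1cc(OC)c(OC)c(OC)c1OC
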